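All runs are calculated for an exercise.

Ask which flask holds the most open intermediate at 6.0 h and again at 2.0 d. The recipes keep starting material and reagent fixed and move the partner from 0.120 M to 1.50 M, so look for what the partner does.

| setting | blue | teal | summer | spring | winter | noon | autumn | dawn |
|---|---|---|---|---|---|---|---|---|
| starting material | 0.13 M | 0.40 M | 0.20 M | 0.20 M | 0.20 M | 0.20 M | 0.20 M | 0.20 M |
| partner | 0.36 M | 0.36 M | 0.250 M | 0.500 M | 1.50 M | 0.120 M | 0.800 M | 0.360 M |
| reagent | 0.20 M | 0.20 M | 0.200 M | 0.200 M | 0.200 M | 0.200 M | 0.200 M | 0.200 M |
| remark | run made earlier | run made earlier |  |  |  |  |  |  |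
| time |  |  | 6.0 h | 6.0 h | 6.0 h | 6.0 h | 6.0 h | 6.0 h |

- the flasks put in order of amount of open intermediate, in percent of the starting material charged, best first, at 6.0 h (summer / spring / winter / noon / autumn / dawn)
- the same order at 2.0 d (summer / spring / winter / noon / autumn / dawn)
- the amount of open intermediate, in percent of the starting material charged of the flask you put first, at 6.0 h
- the amount of open intermediate, in percent of the starting material charged of the flask you put last, at 6.0 h

| run | time / h | open intermediate / % | target / % | starting material / % |
|---|---|---|---|---|
| blue | 0.250 | 6.9 | 0 | 94.9 |
| blue | 0.500 | 8.8 | 0 | 88.3 |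
| blue | 0.833 | 12.0 | 1.2 | 78.6 |
| blue | 1.33 | 16.5 | 0 | 67.3 |
| blue | 2.00 | 20.4 | 1.5 | 51.2 |
| blue | 4.00 | 22.7 | 2.3 | 26.0 |
| teal | 0.250 | 4.3 | 0.1 | 93.0 |
| teal | 0.500 | 7.7 | 0 | 88.6 |
| teal | 0.833 | 10.2 | 0.2 | 82.9 |
| teal | 1.33 | 13.8 | 0 | 73.2 |
| teal | 2.00 | 17.4 | 1.3 | 67.5 |
| teal | 4.00 | 19.8 | 0 | 54.9 |

(scatter of a reading: 1 percentage point)



Begin with the last line of teal, at 4.00 h. Teal has lost 45.1% of its starting material, which equals 90.2% of the reagent charged, and the loss is slowing. So treat reagent as the limiting reagent, one reagent per starting material lost.

But open intermediate and target hold 19.8% of the teal charge, so 25.3% has gone unseen. Assume, as my own reading, that partner also takes reagent, and that what this makes quickly removes one starting material. Take that quick step as settled and count how the reagent divides.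

Divide the open intermediate by the unseen loss: 0.783. Multiply by the mean partner over the mean starting material in teal, 0.999, to get 0.782. Call this the selectivity factor: the pull of one starting material on reagent against one partner. It is a reading and carries the scatter.

Now multiply the factor by the starting material and divide by that product plus the partner. With the charges as they stand, this gives the share of reagent that makes open intermediate at the start: 56.6% in noon and 9.44% in winter. Here reagent and starting material charges are equal, so my order runs by rising partner at both times, with noon first. These shares belong to the start, so don't read them as the amounts at either asked time.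

The forecast differs at 6.0 h, giving summer > dawn > spring > noon > autumn > winter with 22% in its first flask and 1.5% in its last, and gives noon > summer > dawn > spring > autumn > winter at 2.0 d. Its ground is that “Intermediate then peaks at a fixed partner exposure”.

The flasks give noon > summer > dawn > spring > autumn > winter at 6.0 h, with 40.1% in noon and 7.12% in winter, and noon > summer > dawn > spring > autumn > winter at 2.0 d.

    starting material + second intermediate → side product (k = 4.00 M⁻¹ h⁻¹)
    open intermediate + second intermediate → target (k = 0.520 M⁻¹ h⁻¹)
    2 second intermediate → homo product (k = 0.00920 M⁻¹ h⁻¹)
    reagent + partner → second intermediate (k = 1.40 M⁻¹ h⁻¹)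
    starting material + reagent → open intermediate (k = 1.10 M⁻¹ h⁻¹)

Carry the factor to winter's neighbour with 0.80 M of starting material. Take its starting material and partner midway between the charge and their values at 6.00 h, so that the share covers the run and not the start. The share is 27.7%, and the reagent is a quarter of that starting material charge, so expect 6.93% of the charge. With 0% of its reagent left, that flask holds 0.147% target and 7.04% open intermediate.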